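## The problem

Compound 13 has a thymol-type skeleton (thymol numbering: C1 carries C7, C3 the phenolic oxygen, C4 the side-chain carbon C8). Its two rings share no atom: a benzene ring, and an oxirane attached to C4 through its quaternary carbon C8. The oxirane is built from C8, the methylene C9 and the ring oxygen, and the fourth ligand of C8 is the acyloxymethyl carbon C10. C8 (R in 13) is the only stereocentre, so no resident centre can control it and its sense must come from a chiral catalyst or reagent; the E geometry of the tiglate can be bought. Three hydroxyl functions have to be told apart, because the phenol carries a tiglate while C7–O and C10–O carry isobutyrates. The tertiary benzylic oxirane ionises at C8 under acid, which means opening and racemisation, and the aryl tiglate is an activated ester that hydroxide, alkoxide or a neighbouring hydroxyl group will take. A free phenol or phenoxide at C3 would lie within reach of C9 and would turn the oxirane into a dihydrobenzofuran, so the tiglate must be in place before the oxirane exists; its alkene is also a second possible site for any oxidant. What opens the way is that O–C8–C9 with C10–O on C8 is the 2,3-epoxy alcohol pattern: without the C10 acyl group and the ring oxygen the molecule is a 2-arylallyl alcohol, whose hydroxyl group can hold a chiral titanium peroxide over the C8=C9 bond.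

## Retrosynthesis

**13 ⇒ 12 + 5 (acyl–O bond at C10).**
- This ester bond is cut first because it uncovers the hydroxyl group that the epoxidation needs.
- Cutting the tiglate instead would put a phenol beside the oxirane. Cutting the C7 ester would free a hydroxyl group that has no task.
- The (S)-glycidol 12 is one acyl group simpler and shows the epoxy alcohol retron.
- The forward acylation with 5 must be cold, fast and free of acid.
- It touches no bond at C8. The descriptor changes from S to R only because acylated C10 outranks C9.

**12 ⇒ 11 (O–C8 and O–C9 together).**
- Both oxirane bonds are cut at once, which leads to the achiral, planar allylic alcohol 11.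
- Cutting O–C9 alone would call for a tertiary C8 alkoxide and a leaving group on C9. That alkoxide sits six atoms from the tiglate carbonyl and would take the acyl group before it closes the ring.
- Cutting C8–C9 (methylene transfer to a ketone) needs a basic ylide and has no handle for face control.
- The double cut removes the ring and the stereocentre in one move, the largest simplification on offer.
- The forward step must choose one face of a 1,1-disubstituted alkene, ignore the tiglate alkene, and run cold and nearly neutral. Binding of the C10 hydroxyl group to the metal serves all three demands.

**11 ⇒ 10 (O–Si bond).**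
- In 11 a primary alcohol stands close to an activated aryl ester, and transfer of the acyl group to the alcohol is downhill.
- 11 should therefore never meet base or heat, and it is traced to the silyl ether 10.
- This costs one step in the main line but takes the hydroxyl group out of the cross-coupling.
- The unmasking must be done with acidic fluoride, not with a basic one.

**10 ⇒ 6 + 9 (C4–C8 bond).**
- The sp2–sp2 bond between ring and side chain is cut to give aryl bromide 6 and alkenyl boronate 9.
- A cut at C8=C9 (methylenation of an aryl ketone) again needs a basic ylide next to the aryl ester. A cut at C8–C10 leaves a styrene that must be hydroxymethylated.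
- The C4–C8 cut is convergent. One half holds the arene with two esters already sorted, and the other holds C8, C9 and C10 at their final oxidation level.
- The coupling must activate boron without hydroxide or alkoxide.

**6 ⇒ 4 + 5 (acyl–O bond at C7).**
- With the phenol already esterified only one hydroxyl group is left in 4, so this acylation needs no selectivity.
- Its reagent, 5, is the one used again in the last step.

**4 ⇒ 2 + 3 (acyl–O bond at the phenol).**
- The phenol of 2 is far more acidic than the benzylic alcohol, so a weak inorganic base singles it out for acid chloride 3.
- Acylating the phenol first uses this natural difference. The reverse order would need a device to shield the phenol.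

**2 ⇒ 1 (oxidation level of C7).**
- The benzylic alcohol comes from the ester of commercial 1 by hydride reduction.
- Bromine, phenol and C7 already stand in the 4, 3, 1 relation of the target, so no aromatic substitution has to be controlled.

**9 ⇒ 8 (C–B bond).**
- The boronate is traced to alkenyl bromide 8 by palladium-catalysed borylation.
- Halogen–metal exchange is avoided because a 2-metallated allyl silyl ether can pass silicon from oxygen to carbon.

**8 ⇒ 7 (O–Si bond).** Silylation of commercial 2-bromoallyl alcohol 7 is the only other step in the three-carbon branch.

## Roads not taken

**Alternative 1:** The cut falls on C8–O and C8–C9, both traced to a carbene carbon.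
- *Forward key step.* Rh2(OAc)4 would turn the aryldiazoacetate A1 into a rhodium carbene, and water A2 would add to give an oxonium ylide. A BINOL phosphoric acid with 2,4,6-triisopropylphenyl groups at the 3,3' positions would then steer the aldol-type capture of that ylide by formaldehyde A3, giving the diol ester A4.
- *Merits.* Quaternary C8 is made with one C–O and one C–C bond in a single catalytic step from very small pieces. Its two carbon arms (ester and CH2OH) are chemically distinct from the outset, a clearer differentiation than in 12.
- *Weak points in the key step.* The ylide can collapse by proton shift to plain O–H insertion before it meets A3. Aqueous A3 brings a large excess of A2. The ortho-silyloxy group crowds both the carbene carbon and the chiral ion pair.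
- *Weak points afterwards.* No ring is closed. After A4 there remain:
  - activation of the primary hydroxyl group and base closure;
  - reduction of the ethyl ester, which also strips the C7 isobutyrate (repairable, since both positions end as isobutyrates), and double acylation;
  - phenol desilylation and tigloylation.

  That is about six steps, and the last two set a phenoxide free beside the finished oxirane.
- *Comparison.* The chosen plan forms ring and stereocentre together, one step from 13 and with the tiglate already on.

**Alternative 2:** The cut is one O–CH2 bond of the oxirane, traced to the prochiral dichlorohydrin A5.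
- *Forward key step.* A halohydrin dehalogenase of the HheC type would deprotonate the tertiary hydroxyl group and let it displace chloride from one of the two enantiotopic CH2Cl arms, giving the (S)-chloromethyl oxirane A6.
- *Merits.* It is a desymmetrisation, so all the material can in principle be used. It closes the ring and sets C8 in one mild, neutral aqueous step, and A5 is quickly assembled. In these respects it equals the chosen key step.
- *Weak points in the key step.* A 2-aryl substrate with an ortho-alkoxy group is large for this active site and poorly soluble in buffer. The enzyme also catalyses the reverse opening by chloride, which wears down the enantiomeric purity.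
- *Stereochemical hazard.* A6 as drawn leads to 13 only if the carboxylate enters at the oxirane methylene and the alkoxide then recloses on CH2Cl. Direct displacement of chloride gives the enantiomer. The neopentyl-like CH2Cl favours the first path, but any leakage lowers the purity.
- *Weak points afterwards.* Silyl removal and acylation at C7 are still needed, followed by removal of the allyl group and tigloylation, which again frees the phenol next to the oxirane.
- *Comparison.* The chosen plan has no such ambiguity, because the oxygen on C10 never leaves its carbon, and it needs no phenol deprotection after the ring is made.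

**Alternative 3:** The cuts are C4–C8 and C10–O.
- *Forward key step.* Zerovalent palladium from Pd(OAc)2 and PPh3 would insert into aryl iodide A7. The arylpalladium would add to the central carbon of propadiene A8, and caesium isobutyrate A9 would attack a terminus of the symmetrical 2-aryl-π-allyl complex to give A10.
- *Merits.* This is the shortest way to the full skeleton with all three esters, and A10 is one oxygen atom short of 13. No protecting group is used, the symmetrical allyl unit poses no regiochemical question, and A7 is as easy to make as 6. In step count it beats the chosen plan by two steps in the longest line and about four overall.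
- *Weak points.*
  - The key step makes neither the ring nor the stereocentre.
  - The remaining step is an undirected enantioselective epoxidation of a 1,1-disubstituted, ortho-substituted styrene. This is the least reliable alkene class for chiral manganese salen complexes and chiral dioxiranes, and the dioxirane method runs in a basic buffer that threatens the aryl ester.
  - A10 cannot be fed into a directed epoxidation, since its two isobutyrates cannot be cleaved selectively.
  - A9 may exchange acyl groups with the aryl tiglate at coupling temperature, and A8 is a gas.
- *Comparison.* What the chosen plan sets against the shorter count is a hydroxyl-bound catalyst. This gives a predictable sense and a known level of control for 2-substituted allylic alcohols.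

Key step: step 8

Assumption: the drawn configuration (C8 = R in 13) is taken as the one wanted, and tigloyl chloride 3 is taken as a commercial reagent of E geometry.

## Steps

Step 1
Reactants: 1 methyl 4-bromo-3-hydroxybenzoate
Product: 2 2-bromo-5-(hydroxymethyl)phenol
Conditions: iBu2AlH (3.5 equiv), CH2Cl2, −78 → 0 °C; aq. potassium sodium tartrate
Reagents that add atoms: none
Why: Hydride reduction of an ester: the first equivalent is spent on the phenol (aluminium phenoxide and H2), and two more take the ester through the aldehyde to the benzylic alkoxide. The aryl bromide is inert to this reagent at or below 0 °C.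

Step 2
Reactants: 2 2-bromo-5-(hydroxymethyl)phenol; 3 tigloyl chloride [(E)-2-methylbut-2-enoyl chloride]
Product: 4 2-bromo-5-(hydroxymethyl)phenyl (E)-2-methylbut-2-enoate
Conditions: K2CO3 (1.2 equiv), acetone, 0 °C, slow addition of 3 (1.0 equiv)
Reagents that add atoms: none
Why: Chemoselective phenoxide acylation of the Schotten–Baumann type: K2CO3 deprotonates only the much more acidic o-bromophenol, and the phenoxide outruns the neutral benzylic alcohol for the single equivalent of 3. An inorganic base is used because tertiary amines can convert 3 into a vinylketene and so deliver the deconjugated ester; the E alkene is not touched.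

Step 3
Reactants: 4 2-bromo-5-(hydroxymethyl)phenyl (E)-2-methylbut-2-enoate; 5 isobutyric anhydride
Product: 6 2-bromo-5-[(isobutyryloxy)methyl]phenyl (E)-2-methylbut-2-enoate
Conditions: 5 (1.3 equiv), pyridine, DMAP (5 mol%), CH2Cl2, 0 °C → rt
Reagents that add atoms: none
Why: DMAP-catalysed acylation of a primary alcohol with an anhydride. Only one hydroxyl group is left, and the hindered, conjugated aryl ester is stable to pyridine at room temperature.

Step 4
Reactants: 7 2-bromoprop-2-en-1-ol
Product: 8 (2-bromoallyloxy)(tert-butyl)dimethylsilane
Conditions: TBSCl, imidazole, CH2Cl2, 0 °C → rt
Reagents that add atoms: tert-butyldimethylsilyl chloride, CC(C)(C)[Si](C)(C)Cl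
Why: Standard imidazole-promoted silylation of a primary alcohol. The TBS ether withstands palladium catalysis and weak bases and leaves later under acidic fluoride.

Step 5
Reactants: 8 (2-bromoallyloxy)(tert-butyl)dimethylsilane
Product: 9 tert-butyldimethyl{[2-(4,4,5,5-tetramethyl-1,3,2-dioxaborolan-2-yl)prop-2-en-1-yl]oxy}silane
Conditions: B2pin2, PdCl2(dppf) (3 mol%), KOAc, 1,4-dioxane, 80 °C
Reagents that add atoms: bis(pinacolato)diboron, CC1(C)OB(OC1(C)C)B1OC(C)(C)C(C)(C)O1
Why: Miyaura borylation of an alkenyl bromide: oxidative addition of zerovalent palladium to C–Br, acetate-assisted transmetalation with B2pin2, then reductive elimination. KOAc is too weak a base to promote coupling of 9 with unreacted 8, and the silyloxy group is too poor a leaving group for β-elimination to an allene.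

Step 6
Reactants: 6 2-bromo-5-[(isobutyryloxy)methyl]phenyl (E)-2-methylbut-2-enoate; 9 tert-butyldimethyl{[2-(4,4,5,5-tetramethyl-1,3,2-dioxaborolan-2-yl)prop-2-en-1-yl]oxy}silane
Product: 10 2-[3-(tert-butyldimethylsilyloxy)prop-1-en-2-yl]-5-[(isobutyryloxy)methyl]phenyl (E)-2-methylbut-2-enoate
Conditions: Pd(OAc)2 (3 mol%), SPhos (6 mol%), CsF (3 equiv), 1,4-dioxane, 60 °C
Reagents that add atoms: none
Why: Suzuki–Miyaura coupling forms C4–C8; fluoride activates the boronate without hydroxide or alkoxide, so the aryl tiglate and the benzylic isobutyrate should persist. The bulky, electron-rich phosphine speeds oxidative addition and transmetalation at the ortho-substituted bromide, which leaves the arylpalladium little time to engage the tiglate alkene. CsF is barely soluble in dioxane, and primary alkyl TBS ethers normally withstand it.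

Step 7
Reactants: 10 2-[3-(tert-butyldimethylsilyloxy)prop-1-en-2-yl]-5-[(isobutyryloxy)methyl]phenyl (E)-2-methylbut-2-enoate
Product: 11 2-(3-hydroxyprop-1-en-2-yl)-5-[(isobutyryloxy)methyl]phenyl (E)-2-methylbut-2-enoate
Conditions: HF·pyridine, THF, 0 °C (plastic vessel)
Reagents that add atoms: none
Why: Fluoride-induced cleavage of a silyl ether, driven by the Si–F bond. The acidic reagent keeps the medium free of alkoxide and phenoxide, so the three esters stay and the shift of the tigloyl group to the new hydroxyl group is not triggered. Compound 11 is kept cold and used promptly.

Step 8
Reactants: 11 2-(3-hydroxyprop-1-en-2-yl)-5-[(isobutyryloxy)methyl]phenyl (E)-2-methylbut-2-enoate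
Product: 12 2-[(2S)-2-(hydroxymethyl)oxiran-2-yl]-5-[(isobutyryloxy)methyl]phenyl (E)-2-methylbut-2-enoate
Conditions: Ti(OiPr)4 (10 mol%), diisopropyl L-(+)-tartrate (12 mol%), tBuOOH (2 equiv, anhydrous in decane), powdered 4 Å MS, CH2Cl2, −20 °C
Reagents that add atoms: tert-butyl hydroperoxide, CC(C)(C)OO
Why: Sharpless asymmetric epoxidation of a 2-substituted primary allylic alcohol, a known and well-behaved substrate class. Alkoxide exchange between Ti(OiPr)4 and the tartrate gives the dimer [Ti(tartrate)(OiPr)2]2, and on one tetravalent titanium centre the two remaining isopropoxides are replaced by the C10 alkoxide of 11 and by bidentate tert-butyl peroxide. The C8=C9 π bond attacks the peroxide oxygen that carries no tert-butyl group along the O–O axis, so O–C8 and O–C9 form in one concerted spiro-type oxygen-atom transfer and the oxirane closes as a [2+1] addition, while tert-butoxide stays on titanium and is exchanged for the next substrate. C8 is the only new stereocentre and the tartrate controls it: the L-(+) ester turns allyl alcohol into (S)-glycidol and 2-methylallyl alcohol into (S)-2-methylglycidol, and here it should deliver oxygen to the Si face of C8 (ranking C10 > aryl > C9); because the aryl carbon (C,C,C) ranks below both CH2O carbons it takes the place of H or CH3 as lowest ligand, and the descriptor stays S. Chemoselectivity over the tiglate alkene is needed, and it is secured because only the alkene tethered through the C10 alkoxide lies next to the activated peroxide and the enoate is electron-poor. Catalytic titanium, sieves and −20 °C hold back opening at C9 by isopropoxide, ionisation at benzylic C8 and titanium-mediated transfer of the aryl tiglate. The work-up has to be non-hydrolytic (reductive quench of excess peroxide, filtration, chromatography on deactivated silica), because the usual aqueous NaOH treatment would cleave the aryl ester, and 12 is carried on at once.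

Step 9
Reactants: 12 2-[(2S)-2-(hydroxymethyl)oxiran-2-yl]-5-[(isobutyryloxy)methyl]phenyl (E)-2-methylbut-2-enoate; 5 isobutyric anhydride
Product: 13 2-{(2R)-2-[(isobutyryloxy)methyl]oxiran-2-yl}-5-[(isobutyryloxy)methyl]phenyl (E)-2-methylbut-2-enoate (CNP0189152.1)
Conditions: 5 (1.5 equiv), pyridine, DMAP (5 mol%), CH2Cl2, 0 °C
Reagents that add atoms: none
Why: Pyridine/DMAP-catalysed acylation of a primary alcohol with an anhydride; no bond to C8 is touched, so the configuration is kept and only the descriptor changes from S to R, because acylated C10 now outranks C9. The cold, buffered medium avoids acid opening at C8, and a Payne shift of the alkoxide, should it occur, is degenerate here (inversion at C8 together with exchange of the roles of C9 and C10 returns the same enantiomer).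

## Compound list

1 | methyl 4-bromo-3-hydroxybenzoate | COC(=O)c1ccc(Br)c(O)c1 | starting material
2 | 2-bromo-5-(hydroxymethyl)phenol | OCc1ccc(Br)c(O)c1 | intermediate
3 | tigloyl chloride, (E)-2-methylbut-2-enoyl chloride | C/C=C(\C)C(=O)Cl | starting material
4 | 2-bromo-5-(hydroxymethyl)phenyl (E)-2-methylbut-2-enoate | C/C=C(\C)C(=O)Oc1cc(CO)ccc1Br | intermediate
5 | isobutyric anhydride | CC(C)C(=O)OC(=O)C(C)C | starting material
6 | 2-bromo-5-[(isobutyryloxy)methyl]phenyl (E)-2-methylbut-2-enoate | C/C=C(\C)C(=O)Oc1cc(COC(=O)C(C)C)ccc1Br | intermediate
7 | 2-bromoprop-2-en-1-ol | C=C(Br)CO | starting material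
8 | (2-bromoallyloxy)(tert-butyl)dimethylsilane | C=C(Br)CO[Si](C)(C)C(C)(C)C | intermediate
9 | tert-butyldimethyl{[2-(4,4,5,5-tetramethyl-1,3,2-dioxaborolan-2-yl)prop-2-en-1-yl]oxy}silane | C=C(CO[Si](C)(C)C(C)(C)C)B1OC(C)(C)C(C)(C)O1 | intermediate
10 | 2-[3-(tert-butyldimethylsilyloxy)prop-1-en-2-yl]-5-[(isobutyryloxy)methyl]phenyl (E)-2-methylbut-2-enoate | C/C=C(\C)C(=O)Oc1cc(COC(=O)C(C)C)ccc1C(=C)CO[Si](C)(C)C(C)(C)C | intermediate
11 | 2-(3-hydroxyprop-1-en-2-yl)-5-[(isobutyryloxy)methyl]phenyl (E)-2-methylbut-2-enoate | C/C=C(\C)C(=O)Oc1cc(COC(=O)C(C)C)ccc1C(=C)CO | intermediate
12 | 2-[(2S)-2-(hydroxymethyl)oxiran-2-yl]-5-[(isobutyryloxy)methyl]phenyl (E)-2-methylbut-2-enoate | C/C=C(\C)C(=O)Oc1cc(COC(=O)C(C)C)ccc1[C@]1(CO)CO1 | intermediate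
13 | 2-{(2R)-2-[(isobutyryloxy)methyl]oxiran-2-yl}-5-[(isobutyryloxy)methyl]phenyl (E)-2-methylbut-2-enoate | C/C=C(\C)C(=O)Oc1cc(COC(=O)C(C)C)ccc1[C@]1(COC(=O)C(C)C)CO1 | target

## Step count and least certain steps

Total step count: 9. Longest linear sequence: 7 (steps 1, 2, 3, 6, 7, 8, 9). Steps 4 and 5 form the short branch.

**Step 8 (key step).**
- *Most likely failure.* Enantioface selection may be incomplete, because the ortho-acyloxy aryl group is twisted out of the alkene plane and acts as a bulky 2-substituent that presses on the tartrate ester groups. Slow turnover would also give time for titanium-mediated tigloyl transfer to the C10 oxygen and for opening of the oxirane.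
- *Fallback.* Resolution replaces asymmetric catalysis, setting out from 11. Hydroxyl-directed epoxidation with VO(acac)2 and tBuOOH in toluene at 0 °C should give the racemic 2-arylglycidol F1 with the same preference over the tiglate alkene. The enantiomers of F1 are separated by preparative chromatography on a polysaccharide carbamate chiral phase. The S enantiomer is 12, where the route is rejoined, and the price is half of the material.

**Step 7.**
- *Most likely failure.* The tigloyl group may migrate from the phenol oxygen to the freed C10 hydroxyl group through a seven-membered tetrahedral intermediate. This is downhill because an aryl ester becomes an alkyl ester, and it is helped by any basic species during cleavage or work-up.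
- *Fallback.* The hydroxyl group is introduced by C–H oxidation instead of unmasking, setting out from 6. Suzuki–Miyaura coupling with commercial isopropenylboronic acid pinacol ester under the conditions of step 6 gives the isopropenyl arene F2. Allylic hydroxylation with catalytic SeO2 and tBuOOH in CH2Cl2 (ene reaction, then [2,3]-shift) should then attack the one allylic methyl group on an electron-rich alkene and give 11, where the route is rejoined. No silyl ether or fluoride is involved, the medium is weakly acidic, and steps 4 and 5 fall away.

**Step 6.**
- *Most likely failures.* Basic fluoride at 60 °C may cleave or transfer the aryl tiglate, fluoride may attack the silyl ether, and the arylpalladium may insert into the neighbouring tiglate alkene if transmetalation is slow.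
- *Fallback.* The coupling is done before any ester is present, setting out from 2 and 9. PdCl2(dppf), aqueous K2CO3 and dioxane at 80 °C give the phenol diol mono-silyl ether F3. Phenoxide-selective acylation with 3 (K2CO3, acetone, 0 °C) gives the tiglate F4, and acylation with 5 (pyridine, DMAP) gives 10, where the route is rejoined. The total stays at nine steps and the longest line grows by one.

**Step 2.**
- *Most likely failures.* Site selectivity may be lost (acylation of the benzylic hydroxyl group or of both oxygens), and some of the acyl group may be deconjugated.
- *Fallback.* The order is reversed under enzyme control, setting out from 2. Candida antarctica lipase B with vinyl isobutyrate in tert-butyl methyl ether at room temperature acylates only the aliphatic hydroxyl group and gives the phenolic benzyl ester F5. Its single remaining hydroxyl group is acylated with 3 and K2CO3 in acetone to give 6, where the route is rejoined with the same number of steps.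

**Step 5.**
- *Most likely failures.* Freshly formed boronate may couple with unreacted bromide to give a diene dimer, and the alkenyl boronate may undergo protodeborylation on isolation.
- *Fallback.* The polarity of the coupling is exchanged, setting out from 6. Miyaura borylation (B2pin2, PdCl2(dppf), KOAc, dioxane, 80 °C) gives the aryl boronate F6. This is coupled with bromide 8 under the conditions of step 6 to give 10, where the route is rejoined. The longest line grows by one step.

## Further compounds

F1 | step 8 | racemic 2-[2-(hydroxymethyl)oxiran-2-yl]-5-[(isobutyryloxy)methyl]phenyl (E)-2-methylbut-2-enoate | C/C=C(\C)C(=O)Oc1cc(COC(=O)C(C)C)ccc1C1(CO)CO1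
F2 | step 7 | 5-[(isobutyryloxy)methyl]-2-(prop-1-en-2-yl)phenyl (E)-2-methylbut-2-enoate | C/C=C(\C)C(=O)Oc1cc(COC(=O)C(C)C)ccc1C(C)=C
F3 | step 6 | 2-[3-(tert-butyldimethylsilyloxy)prop-1-en-2-yl]-5-(hydroxymethyl)phenol | OCc1ccc(C(=C)CO[Si](C)(C)C(C)(C)C)c(O)c1
F4 | step 6 | 2-[3-(tert-butyldimethylsilyloxy)prop-1-en-2-yl]-5-(hydroxymethyl)phenyl (E)-2-methylbut-2-enoate | C/C=C(\C)C(=O)Oc1cc(CO)ccc1C(=C)CO[Si](C)(C)C(C)(C)C
F5 | step 2 | (4-bromo-3-hydroxyphenyl)methyl 2-methylpropanoate | CC(C)C(=O)OCc1ccc(Br)c(O)c1
F6 | step 5 | 5-[(isobutyryloxy)methyl]-2-(4,4,5,5-tetramethyl-1,3,2-dioxaborolan-2-yl)phenyl (E)-2-methylbut-2-enoate | C/C=C(\C)C(=O)Oc1cc(COC(=O)C(C)C)ccc1B1OC(C)(C)C(C)(C)O1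
A1 | alternative 1 | ethyl 2-diazo-2-{2-(tert-butyldimethylsilyloxy)-4-[(isobutyryloxy)methyl]phenyl}acetate | CCOC(=O)C(=[N+]=[N-])c1ccc(COC(=O)C(C)C)cc1O[Si](C)(C)C(C)(C)C
A2 | alternative 1 | water | O
A3 | alternative 1 | formaldehyde | C=O
A4 | alternative 1 | ethyl 2-{2-(tert-butyldimethylsilyloxy)-4-[(isobutyryloxy)methyl]phenyl}-2,3-dihydroxypropanoate, single enantiomer at quaternary C8 | CCOC(=O)[C@](O)(CO)c1ccc(COC(=O)C(C)C)cc1O[Si](C)(C)C(C)(C)C
A5 | alternative 2 | 2-{2-(allyloxy)-4-[(tert-butyldimethylsilyloxy)methyl]phenyl}-1,3-dichloropropan-2-ol | C=CCOc1cc(CO[Si](C)(C)C(C)(C)C)ccc1C(O)(CCl)CCl
A6 | alternative 2 | (S)-2-{2-(allyloxy)-4-[(tert-butyldimethylsilyloxy)methyl]phenyl}-2-(chloromethyl)oxirane | C=CCOc1cc(CO[Si](C)(C)C(C)(C)C)ccc1[C@]1(CO1)CCl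
A7 | alternative 3 | 2-iodo-5-[(isobutyryloxy)methyl]phenyl (E)-2-methylbut-2-enoate | C/C=C(\C)C(=O)Oc1cc(COC(=O)C(C)C)ccc1I
A8 | alternative 3 | propadiene | C=C=C
A9 | alternative 3 | caesium isobutyrate | CC(C)C(=O)[O-].[Cs+]
A10 | alternative 3 | 2-[3-(isobutyryloxy)prop-1-en-2-yl]-5-[(isobutyryloxy)methyl]phenyl (E)-2-methylbut-2-enoate | C/C=C(\C)C(=O)Oc1cc(COC(=O)C(C)C)ccc1C(=C)COC(=O)C(C)C
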